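**Strategy.** Ring A is disconnected across C3a–C4 and C7–C7a. Its C3a–C7a edge is the C4=C5 double bond of a trans-2,3-dihydrofuran that already carries C2 and C3. C4 (with its carbonyl carbon) and C7 (with its oxygen) are C6 and C3 of a 3-benzyloxy-2-pyrone. One operation (cycloaddition, CO2 loss, aromatisation) builds the whole benzo ring. The dihydrofuran is used as the 5-silyloxy derivative of an aldol-derived lactone. C7a therefore arrives at the aryl-ether oxidation level, and silanol loss replaces an oxidant that would attack the dihydrofuran. The pyrone carries a Weinreb amide at C6, which steers the regiochemistry and later gives the aldehyde directly.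

Key step: step 9

Remark: atom labels C2 to C7a follow the benzofuran numbering of the target. The transient centres of the two unisolated key-step intermediates are left undefined, because a mixture of endo/exo and facial isomers is expected and all of them converge on one arene.

Step 1
Reactants: 1 (S)-4-benzyl-1,3-oxazolidin-2-one; 2 methyl 4-chloro-4-oxobutanoate
Product: 3 methyl 4-[(4S)-4-benzyl-2-oxo-1,3-oxazolidin-3-yl]-4-oxobutanoate
Conditions: Et3N, DMAP (cat.), CH2Cl2, 0 °C to rt
Reagents that add atoms: none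
Why: DMAP-catalysed N-acylation of an oxazolidinone by an acid chloride is routine and leaves the methyl ester and the auxiliary stereocentre untouched.

Step 2
Reactants: 3 methyl 4-[(4S)-4-benzyl-2-oxo-1,3-oxazolidin-3-yl]-4-oxobutanoate; 4 3,4-bis(benzyloxy)benzaldehyde
Product: 7 (4S)-4-benzyl-3-{(2S,3S)-2-[3,4-bis(benzyloxy)phenyl]-5-oxooxolane-3-carbonyl}-1,3-oxazolidin-2-one (trans lactone), via boron enolate 5 (not isolated), via aldol adduct 6 (not isolated)
Conditions: Bu2BOTf, Et3N, CH2Cl2, 0 °C; 4, −78 to 0 °C; H2O2, MeOH, pH 7 buffer; then PPTS (cat.), CH2Cl2, rt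
Reagents that add atoms: none
Why: In this Evans syn-aldol reaction only the imide is enolised, the (Z)-boron enolate reacts through a Zimmerman–Traxler chair on the face away from the benzyl group of the (S)-auxiliary and so sets future C3 and C2 (both S), and acid-catalysed transesterification of the syn adduct onto the γ-ester should give the trans lactone.

Step 3
Reactants: 7 (4S)-4-benzyl-3-{(2S,3S)-2-[3,4-bis(benzyloxy)phenyl]-5-oxooxolane-3-carbonyl}-1,3-oxazolidin-2-one
Product: 9 (2S,3S)-2-[3,4-bis(benzyloxy)phenyl]-5-oxooxolane-3-carboxylic acid, via peroxy acid 8 (not isolated)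
Conditions: LiOH, H2O2, THF–H2O, 0 °C; aq. Na2SO3; then HCl to pH 2
Reagents that add atoms: hydrogen peroxide, OO
Why: Hydroperoxide cleaves the exocyclic imide carbonyl selectively (standard auxiliary removal), sulfite reduces the peroxy acid, and any lactone opened by hydroxide closes again on acidification with both centres unchanged.

Step 4
Reactants: 9 (2S,3S)-2-[3,4-bis(benzyloxy)phenyl]-5-oxooxolane-3-carboxylic acid
Product: 10 methyl (2S,3S)-2-[3,4-bis(benzyloxy)phenyl]-5-oxooxolane-3-carboxylate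
Conditions: TMSCHN2, PhMe–MeOH, 0 °C
Reagents that add atoms: (trimethylsilyl)diazomethane, C[Si](C)(C)C=[N+]=[N-]
Why: Diazoalkane O-methylation of a carboxylic acid runs under neutral conditions, so neither the lactone nor the epimerisable C3 centre is disturbed.

Step 5
Reactants: 10 methyl (2S,3S)-2-[3,4-bis(benzyloxy)phenyl]-5-oxooxolane-3-carboxylate
Product: 11 methyl (2S,3S)-2-[3,4-bis(benzyloxy)phenyl]-5-[(tert-butyldimethylsilyl)oxy]-2,3-dihydrofuran-3-carboxylate
Conditions: TBSOTf (1.1 equiv), Et3N, CH2Cl2, 0 °C; cold aq. NaHCO3, pentane extraction, used crude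
Reagents that add atoms: tert-butyldimethylsilyl trifluoromethanesulfonate, CC(C)(C)[Si](C)(C)OS(=O)(=O)C(F)(F)F
Why: In this soft enolisation and O-silylation the lactone carbonyl is the more Lewis-basic site and its unhindered CH2 the more acidic one, so the silyl triflate/amine pair should give the cyclic silyl ketene acetal while the tertiary C3–H next to the methyl ester is left alone.

Step 6
Reactants: 12 mucic acid (galactaric acid)
Product: 14 3-hydroxy-2-oxo-2H-pyran-6-carboxylic acid, via acetoxypyrone acid 13 (not isolated)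
Conditions: Ac2O, pyridine, 90 °C; concentrate; then 6 M aq. HCl, 60 °C
Reagents that add atoms: none
Why: In this acetylative dehydration of an aldaric acid, peracetylation, δ-lactonisation and two β-eliminations of acetic acid give the 3-acetoxy-2-pyrone-6-carboxylic acid (a known conversion of mucic acid), and aqueous acid then hydrolyses the enol acetate, all four stereocentres being erased.

Step 7
Reactants: 14 3-hydroxy-2-oxo-2H-pyran-6-carboxylic acid
Product: 15 3-hydroxy-N-methoxy-N-methyl-2-oxo-2H-pyran-6-carboxamide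
Conditions: MeONHMe·HCl, EDC·HCl, N-methylmorpholine, DMF, 0 °C to rt
Reagents that add atoms: N,O-dimethylhydroxylamine hydrochloride, CNOC.Cl
Why: Carbodiimide amide coupling gives the Weinreb amide, the weakly basic amine being too poor a nucleophile to open the pyrone and a far better acyl acceptor than the enolic 3-OH.

Step 8
Reactants: 15 3-hydroxy-N-methoxy-N-methyl-2-oxo-2H-pyran-6-carboxamide
Product: 16 3-(benzyloxy)-N-methoxy-N-methyl-2-oxo-2H-pyran-6-carboxamide
Conditions: BnBr, K2CO3, DMF, rt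
Reagents that add atoms: benzyl bromide, BrCc1ccccc1
Why: Williamson etherification of the acidic 3-hydroxy-2-pyrone takes place on oxygen under mild carbonate conditions that leave the ring and the amide intact.

Step 9
Reactants: 11 methyl (2S,3S)-2-[3,4-bis(benzyloxy)phenyl]-5-[(tert-butyldimethylsilyl)oxy]-2,3-dihydrofuran-3-carboxylate; 16 3-(benzyloxy)-N-methoxy-N-methyl-2-oxo-2H-pyran-6-carboxamide
Product: 19 methyl (2S,3S)-7-(benzyloxy)-2-[3,4-bis(benzyloxy)phenyl]-4-[methoxy(methyl)carbamoyl]-2,3-dihydro-1-benzofuran-3-carboxylate, via bridged lactone 17 (not isolated), via cyclohexadiene ketal 18 (not isolated)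
Conditions: 16 (1.5 equiv), 2,6-di-tert-butyl-4-methylpyridine (0.2 equiv), PhMe, 110 °C, sealed tube
Reagents that add atoms: none
Why: Proposed new method: C4 of the silyl ketene acetal 11 (future C3a, the nucleophilic terminus) bonds to C6 of pyrone 16 and C5 (future C7a) to C3 in an asynchronous inverse-electron-demand [4+2] cycloaddition, so ring A closes as a six-membered carbocycle by intermolecular cycloaddition (bridged lactone 17); retro-[4+2] loss of CO2 gives the cyclohexadiene ketal 18, whose C7a–OSi bond ionises and whose C3a proton is then lost, which aromatises the ring without an oxidant. The closest known reaction type is the benzannulation of 2-pyrone esters with acyclic ketene acetals (cycloaddition, CO2 loss, alcohol loss); a lactone-derived endocyclic silyl ketene acetal and a 3-alkoxy-2-pyrone-6-carboxamide have not been used in it. Regioselectivity is required and is secured in 16: attack at C6 develops a lactone dienolate, whereas attack at C3 would develop a much poorer amide dienolate, which is why C6 carries an amide and not an ester. Chemoselectivity of the aromatisation is required and is secured in 11: silanolate is a better leaving group than the secondary alkoxide O1 and leaves behind the better, alkoxy-stabilised cation, so the C7a–O1 bond should stay. No lasting stereocentre is formed, since the centres created at C3a, C4, C7 and C7a are all erased. C2 and C3 come unchanged from 11, because the medium holds neither oxidant nor acid and only a hindered pyridine as buffer.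

Step 10
Reactants: 19 methyl (2S,3S)-7-(benzyloxy)-2-[3,4-bis(benzyloxy)phenyl]-4-[methoxy(methyl)carbamoyl]-2,3-dihydro-1-benzofuran-3-carboxylate
Product: 20 methyl (2S,3S)-7-(benzyloxy)-2-[3,4-bis(benzyloxy)phenyl]-4-formyl-2,3-dihydro-1-benzofuran-3-carboxylate
Conditions: Cp2Zr(H)Cl (1.8 equiv), THF, rt; then H2O, SiO2
Reagents that add atoms: none
Why: In this chemoselective amide-to-aldehyde reduction the zirconium hydride adds to the most Lewis-basic carbonyl and gives a stable zirconium hemiaminal that releases the aldehyde only on work-up, so over-reduction is avoided and the methyl ester, the benzyl ethers and C2/C3 stay untouched.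

Step 11
Reactants: 21 (R)-3-(3,4-dihydroxyphenyl)lactic acid (danshensu)
Product: 22 benzyl (2R)-3-[3,4-bis(benzyloxy)phenyl]-2-hydroxypropanoate
Conditions: BnBr (3.3 equiv), K2CO3, DMF, rt
Reagents that add atoms: benzyl bromide, BrCc1ccccc1
Why: In this Williamson etherification and carboxylate alkylation, carbonate deprotonates only the two phenols and the acid, so the secondary alcohol stays free and the (R)-centre, which takes no part, is retained.

Step 12
Reactants: 22 benzyl (2R)-3-[3,4-bis(benzyloxy)phenyl]-2-hydroxypropanoate; 23 (diethoxyphosphoryl)acetic acid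
Product: 24 benzyl (2R)-3-[3,4-bis(benzyloxy)phenyl]-2-{[(diethoxyphosphoryl)acetyl]oxy}propanoate
Conditions: N,N'-dicyclohexylcarbodiimide, DMAP (cat.), CH2Cl2, 0 °C to rt
Reagents that add atoms: none
Why: Steglich esterification acylates the alcohol oxygen without breaking the C–O bond of the stereocentre, so the (R)-configuration is kept.

Step 13
Reactants: 20 methyl (2S,3S)-7-(benzyloxy)-2-[3,4-bis(benzyloxy)phenyl]-4-formyl-2,3-dihydro-1-benzofuran-3-carboxylate; 24 benzyl (2R)-3-[3,4-bis(benzyloxy)phenyl]-2-{[(diethoxyphosphoryl)acetyl]oxy}propanoate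
Product: 25 methyl (2S,3S)-7-(benzyloxy)-4-[(E)-3-{[(2R)-1-(benzyloxy)-3-[3,4-bis(benzyloxy)phenyl]-1-oxopropan-2-yl]oxy}-3-oxoprop-1-en-1-yl]-2-[3,4-bis(benzyloxy)phenyl]-2,3-dihydro-1-benzofuran-3-carboxylate
Conditions: LiCl, iPr2NEt, MeCN, rt
Reagents that add atoms: none
Why: Under these Horner–Wadsworth–Emmons (Masamune–Roush) conditions the lithium-chelated stabilised phosphonate is deprotonated by a weak amine base and should give the (E)-acrylate, while C3–H and the α-acyloxy ester centre are not enolised.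

Step 14
Reactants: 25 hexabenzyl-protected monomethyl lithospermate
Product: 26 monomethyl lithospermate
Conditions: BCl3 (excess), pentamethylbenzene, CH2Cl2, −78 to −20 °C; then aq. THF
Reagents that add atoms: none
Why: In this Lewis-acid debenzylation BCl3 binds the aryl ether and benzyl ester oxygens and pentamethylbenzene captures the benzyl cations irreversibly (Friedel–Crafts), which should remove five benzyl ethers and the benzyl ester at low temperature without touching the acrylate double bond, the methyl ester or the three stereocentres.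

**Compound list**
1 | (S)-4-benzyl-1,3-oxazolidin-2-one | O=C1N[C@@H](Cc2ccccc2)CO1 | starting material
2 | methyl 4-chloro-4-oxobutanoate | COC(=O)CCC(=O)Cl | starting material
3 | methyl 4-[(4S)-4-benzyl-2-oxo-1,3-oxazolidin-3-yl]-4-oxobutanoate | COC(=O)CCC(=O)N1[C@@H](Cc2ccccc2)COC1=O | intermediate
4 | 3,4-bis(benzyloxy)benzaldehyde | O=Cc1ccc(OCc2ccccc2)c(OCc2ccccc2)c1 | starting material
5 | (Z)-dibutylboron enolate of 3 | COC(=O)C/C=C(\OB(CCCC)CCCC)N1[C@@H](Cc2ccccc2)COC1=O | intermediate
6 | methyl (3S,4S)-3-[(4S)-4-benzyl-2-oxo-1,3-oxazolidine-3-carbonyl]-4-[3,4-bis(benzyloxy)phenyl]-4-hydroxybutanoate (syn aldol adduct) | COC(=O)C[C@@H]([C@H](O)c1ccc(OCc2ccccc2)c(OCc2ccccc2)c1)C(=O)N1[C@@H](Cc2ccccc2)COC1=O | intermediate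
7 | (4S)-4-benzyl-3-{(2S,3S)-2-[3,4-bis(benzyloxy)phenyl]-5-oxooxolane-3-carbonyl}-1,3-oxazolidin-2-one | O=C([C@H]1CC(=O)O[C@@H]1c1ccc(OCc2ccccc2)c(OCc2ccccc2)c1)N1[C@@H](Cc2ccccc2)COC1=O | intermediate
8 | (2S,3S)-2-[3,4-bis(benzyloxy)phenyl]-5-oxooxolane-3-carboperoxoic acid | OOC(=O)[C@H]1CC(=O)O[C@@H]1c1ccc(OCc2ccccc2)c(OCc2ccccc2)c1 | intermediate
9 | (2S,3S)-2-[3,4-bis(benzyloxy)phenyl]-5-oxooxolane-3-carboxylic acid | OC(=O)[C@H]1CC(=O)O[C@@H]1c1ccc(OCc2ccccc2)c(OCc2ccccc2)c1 | intermediate
10 | methyl (2S,3S)-2-[3,4-bis(benzyloxy)phenyl]-5-oxooxolane-3-carboxylate | COC(=O)[C@H]1CC(=O)O[C@@H]1c1ccc(OCc2ccccc2)c(OCc2ccccc2)c1 | intermediate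
11 | methyl (2S,3S)-2-[3,4-bis(benzyloxy)phenyl]-5-[(tert-butyldimethylsilyl)oxy]-2,3-dihydrofuran-3-carboxylate | COC(=O)[C@H]1C=C(O[Si](C)(C)C(C)(C)C)O[C@@H]1c1ccc(OCc2ccccc2)c(OCc2ccccc2)c1 | intermediate
12 | mucic acid (galactaric acid) | O=C(O)[C@H](O)[C@@H](O)[C@@H](O)[C@H](O)C(=O)O | starting material
13 | 3-acetoxy-2-oxo-2H-pyran-6-carboxylic acid | CC(=O)OC1=CC=C(C(=O)O)OC1=O | intermediate
14 | 3-hydroxy-2-oxo-2H-pyran-6-carboxylic acid | OC1=CC=C(C(=O)O)OC1=O | intermediate
15 | 3-hydroxy-N-methoxy-N-methyl-2-oxo-2H-pyran-6-carboxamide | CON(C)C(=O)C1=CC=C(O)C(=O)O1 | intermediate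
16 | 3-(benzyloxy)-N-methoxy-N-methyl-2-oxo-2H-pyran-6-carboxamide | CON(C)C(=O)C1=CC=C(OCc2ccccc2)C(=O)O1 | intermediate
17 | [4+2] adduct of 11 and 16: 2-oxabicyclo[2.2.2]oct-7-en-3-one fused to the oxolane ring (C4 bears the amide and the bridging O, C7 bears OBn and the bridging C=O, C7a bears OTBS and O1; C2 and C3 as in 11, other centres undefined) | COC(=O)[C@H]1C2C3(C(=O)N(C)OC)C=CC(OCc4ccccc4)(C(=O)O3)C2(O[Si](C)(C)C(C)(C)C)O[C@@H]1c1ccc(OCc2ccccc2)c(OCc2ccccc2)c1 | intermediate
18 | 3a,7a-dihydro form of 19 with OTBS on C7a and H on C3a (cyclohexa-1,3-diene, C4=C5 and C6=C7; C2 and C3 as in 11, C3a and C7a undefined) | COC(=O)[C@H]1C2C(C(=O)N(C)OC)=CC=C(OCc3ccccc3)C2(O[Si](C)(C)C(C)(C)C)O[C@@H]1c1ccc(OCc2ccccc2)c(OCc2ccccc2)c1 | intermediate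
19 | methyl (2S,3S)-7-(benzyloxy)-2-[3,4-bis(benzyloxy)phenyl]-4-[methoxy(methyl)carbamoyl]-2,3-dihydro-1-benzofuran-3-carboxylate | COC(=O)[C@H]1c2c(C(=O)N(C)OC)ccc(OCc3ccccc3)c2O[C@@H]1c1ccc(OCc2ccccc2)c(OCc2ccccc2)c1 | intermediate
20 | methyl (2S,3S)-7-(benzyloxy)-2-[3,4-bis(benzyloxy)phenyl]-4-formyl-2,3-dihydro-1-benzofuran-3-carboxylate | COC(=O)[C@H]1c2c(C=O)ccc(OCc3ccccc3)c2O[C@@H]1c1ccc(OCc2ccccc2)c(OCc2ccccc2)c1 | intermediate
21 | (R)-3-(3,4-dihydroxyphenyl)lactic acid (danshensu) | O[C@H](Cc1ccc(O)c(O)c1)C(=O)O | starting material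
22 | benzyl (2R)-3-[3,4-bis(benzyloxy)phenyl]-2-hydroxypropanoate | O[C@H](Cc1ccc(OCc2ccccc2)c(OCc2ccccc2)c1)C(=O)OCc1ccccc1 | intermediate
23 | (diethoxyphosphoryl)acetic acid | CCOP(=O)(CC(=O)O)OCC | starting material
24 | benzyl (2R)-3-[3,4-bis(benzyloxy)phenyl]-2-{[(diethoxyphosphoryl)acetyl]oxy}propanoate | CCOP(=O)(CC(=O)O[C@H](Cc1ccc(OCc2ccccc2)c(OCc2ccccc2)c1)C(=O)OCc1ccccc1)OCC | intermediate
25 | hexabenzyl-protected monomethyl lithospermate (full name in step 13) | COC(=O)[C@H]1c2c(/C=C/C(=O)O[C@H](Cc3ccc(OCc4ccccc4)c(OCc4ccccc4)c3)C(=O)OCc3ccccc3)ccc(OCc3ccccc3)c2O[C@@H]1c1ccc(OCc2ccccc2)c(OCc2ccccc2)c1 | intermediate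
26 | monomethyl lithospermate | COC(=O)[C@H]1c2c(/C=C/C(=O)O[C@H](Cc3ccc(O)c(O)c3)C(=O)O)ccc(O)c2O[C@@H]1c1ccc(O)c(O)c1 | target

**Step count.** Total: 14 steps. Longest linear sequence: 9 steps (1, 2, 3, 4, 5, 9, 10, 13, 14).

**Steps most likely to fail**

1. **Step 9.** The cycloaddition of the donor-substituted pyrone may be too slow. The termini may pair the wrong way round. Aromatisation may proceed by rupture of the C7a–O1 bond instead of the C7a–OSi bond.
   - The fallback uses known chemistry only. It sets out from 4 and comes back at 20.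
   - Corey–Fuchs homologation of 4 (CBr4, PPh3, CH2Cl2) gives 4-(2,2-dibromoethenyl)-1,2-bis(benzyloxy)benzene F1.
   - n-BuLi followed by ClCO2Me gives methyl 3-[3,4-bis(benzyloxy)phenyl]prop-2-ynoate F2.
   - Anti conjugate addition of commercial 4-(benzyloxy)-3-hydroxybenzaldehyde (K2CO3, DMF) gives methyl (Z)-3-[2-(benzyloxy)-5-formylphenoxy]-3-[3,4-bis(benzyloxy)phenyl]prop-2-enoate F3.
   - Condensation with 1-aminoindane, of the handedness that delivers the (2S,3R)-dihydrobenzofuran, gives the chiral aldimine F4.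
   - Imine-directed ortho C–H activation and intramolecular alkylation with [RhCl(coe)2]2 (coe = cyclooctene) and (dicyclohexylphosphino)ferrocene in toluene at 75 °C adds C3a–H syn across the alkene. This gives the cis-(2S,3R)-dihydrobenzofuran imine F5.
   - Aqueous acid frees the cis-(2S,3R)-aldehyde F6. DBU epimerises C3 to the more stable trans isomer 20, whose enantiomeric purity is raised by recrystallisation.

2. **Step 14.** The Lewis acid may ionise the electron-rich benzylic C2–O1 bond, which would lead to ring opening, epimerisation or capture by the scavenger. Cleavage of the benzyl ester may also be incomplete.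
   - The fallback removes all benzyl groups before the alkene exists. It sets out from 20 and 22 and comes back at 26.
   - Hydrogenolysis of 20 (H2, Pd/C, EtOAc) gives methyl (2S,3S)-2-(3,4-dihydroxyphenyl)-4-formyl-7-hydroxy-2,3-dihydro-1-benzofuran-3-carboxylate F7.
   - Heating 22 with Meldrum's acid in toluene gives the malonic half-ester 3-{[(2R)-1-(benzyloxy)-3-[3,4-bis(benzyloxy)phenyl]-1-oxopropan-2-yl]oxy}-3-oxopropanoic acid F8.
   - Hydrogenolysis of F8 gives (2R)-2-[(carboxyacetyl)oxy]-3-(3,4-dihydroxyphenyl)propanoic acid F9.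
   - Knoevenagel–Doebner condensation of F7 with F9 (pyridine, piperidine cat., 60 °C) forms the (E)-acrylate with decarboxylation and gives 26 directly.

3. **Step 5.** The silyl triflate may ionise the benzylic C2–O1 bond. A second silylation at the methyl ester would erase C3. The ketene acetal may also hydrolyse on handling.
   - The fallback replaces soft enolisation by a kinetic metal enolate and the silyloxy group by a true nucleofuge. It sets out from 10 and comes back at 19.
   - KN(SiMe3)2 (THF, −78 °C) followed by (PhO)2P(O)Cl gives methyl (2S,3S)-2-[3,4-bis(benzyloxy)phenyl]-5-[(diphenoxyphosphoryl)oxy]-2,3-dihydrofuran-3-carboxylate F10. This compound tolerates filtration through Et3N-deactivated silica.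
   - Heating F10 with 16 and 2,6-lutidine in toluene should lead through the bridged lactone phosphate F11 and the cyclohexadiene phosphate F12. Loss of phosphate and of the C3a proton then gives 19.

**Further compounds**
F1 | step 9 | 4-(2,2-dibromoethenyl)-1,2-bis(benzyloxy)benzene | BrC(Br)=Cc1ccc(OCc2ccccc2)c(OCc2ccccc2)c1
F2 | step 9 | methyl 3-[3,4-bis(benzyloxy)phenyl]prop-2-ynoate | COC(=O)C#Cc1ccc(OCc2ccccc2)c(OCc2ccccc2)c1
F3 | step 9 | methyl (Z)-3-[2-(benzyloxy)-5-formylphenoxy]-3-[3,4-bis(benzyloxy)phenyl]prop-2-enoate | COC(=O)/C=C(\Oc1cc(C=O)ccc1OCc1ccccc1)c1ccc(OCc2ccccc2)c(OCc2ccccc2)c1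
F4 | step 9 | (E)-aldimine of F3 with 1-aminoindane (one enantiomer; indane stereocentre left unspecified in the SMILES of F4 and F5) | COC(=O)/C=C(\Oc1cc(/C=N/C2CCc3ccccc32)ccc1OCc1ccccc1)c1ccc(OCc2ccccc2)c(OCc2ccccc2)c1
F5 | step 9 | methyl (2S,3R)-7-(benzyloxy)-2-[3,4-bis(benzyloxy)phenyl]-4-[(E)-(2,3-dihydro-1H-inden-1-ylimino)methyl]-2,3-dihydro-1-benzofuran-3-carboxylate | COC(=O)[C@@H]1c2c(/C=N/C3CCc4ccccc43)ccc(OCc3ccccc3)c2O[C@@H]1c1ccc(OCc2ccccc2)c(OCc2ccccc2)c1
F6 | step 9 | methyl (2S,3R)-7-(benzyloxy)-2-[3,4-bis(benzyloxy)phenyl]-4-formyl-2,3-dihydro-1-benzofuran-3-carboxylate | COC(=O)[C@@H]1c2c(C=O)ccc(OCc3ccccc3)c2O[C@@H]1c1ccc(OCc2ccccc2)c(OCc2ccccc2)c1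
F7 | step 14 | methyl (2S,3S)-2-(3,4-dihydroxyphenyl)-4-formyl-7-hydroxy-2,3-dihydro-1-benzofuran-3-carboxylate | COC(=O)[C@H]1c2c(C=O)ccc(O)c2O[C@@H]1c1ccc(O)c(O)c1
F8 | step 14 | 3-{[(2R)-1-(benzyloxy)-3-[3,4-bis(benzyloxy)phenyl]-1-oxopropan-2-yl]oxy}-3-oxopropanoic acid | OC(=O)CC(=O)O[C@H](Cc1ccc(OCc2ccccc2)c(OCc2ccccc2)c1)C(=O)OCc1ccccc1
F9 | step 14 | (2R)-2-[(carboxyacetyl)oxy]-3-(3,4-dihydroxyphenyl)propanoic acid | OC(=O)CC(=O)O[C@H](Cc1ccc(O)c(O)c1)C(=O)O
F10 | step 5 | methyl (2S,3S)-2-[3,4-bis(benzyloxy)phenyl]-5-[(diphenoxyphosphoryl)oxy]-2,3-dihydrofuran-3-carboxylate | COC(=O)[C@H]1C=C(OP(=O)(Oc2ccccc2)Oc2ccccc2)O[C@@H]1c1ccc(OCc2ccccc2)c(OCc2ccccc2)c1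
F11 | step 5 | [4+2] adduct of F10 and 16 (as 17, diphenyl phosphate on C7a; new centres undefined) | COC(=O)[C@H]1C2C3(C(=O)N(C)OC)C=CC(OCc4ccccc4)(C(=O)O3)C2(OP(=O)(Oc4ccccc4)Oc4ccccc4)O[C@@H]1c1ccc(OCc2ccccc2)c(OCc2ccccc2)c1
F12 | step 5 | 3a,7a-dihydro form of 19 with diphenyl phosphate on C7a (as 18; C3a and C7a undefined) | COC(=O)[C@H]1C2C(C(=O)N(C)OC)=CC=C(OCc3ccccc3)C2(OP(=O)(Oc3ccccc3)Oc3ccccc3)O[C@@H]1c1ccc(OCc2ccccc2)c(OCc2ccccc2)c1
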